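Numbering follows labdane: ring A = C1–C5 and C10, ring B = C5–C10, side chain from C11. β is the face of the C10 methyl.
Enabling feature: rings A and B are cis-fused, and H5, the C10 methyl and the C9 side chain all lie on the β face of ring B. This pattern results from an E,E-diene (C5=C6–C7=C8), an E-enone (C9=C10 with a carbonyl at C1) and a transition state with that carbonyl endo.
Retrosynthetic cuts, in order: C11=C12 (Wittig); the C8–OH/C7–OH pair (7β,8β-epoxide); the C6–O bond (allylic transposition of a C6=C7 alkene); a carbonyl restored at C1; C5–C10 and C8–C9 together (Diels–Alder); finally C1–C10 (alkenyllithium plus aldehyde) and C5=C6 (phosphonate olefination).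
Forward: the acyclic C15 trienone is joined from three pieces (steps 1–8) and both rings close in one cycloaddition (step 9). C1 is then deoxygenated, ring B is oxygenated, and the butenone chain is completed before the final diol is released.
Stereochemistry: C5, C9, C10 and a transient C8 come from the alkene geometries and the endo folding, and their absolute sense from a chiral oxazaborolidinium catalyst. C6, C7 and C8 come from attack on the convex β face of the cis-decalin and from anti opening of the epoxide at C8.

Key step: step 9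

Assumption: the α-methyl enone has no α-vinylic hydrogen, so the sense of induction cannot be read from the usual binding picture of this catalyst; the (S)-catalyst is written, and the equally available (R)-catalyst is to be used if the cycloadduct proves to be the mirror image.

Step 1
Reactants: 1 (E)-crotyl bromide
Product: 2 diethyl (E)-but-2-en-1-ylphosphonate
Conditions: P(OEt)3, neat, 120 °C
Reagents that add atoms: triethyl phosphite, CCOP(OCC)OCC
Why: Michaelis–Arbuzov reaction, in which phosphorus attacks the primary allylic carbon and bromide dealkylates the phosphonium salt, leaving the E alkene untouched.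

Step 2
Reactants: 2 diethyl (E)-but-2-en-1-ylphosphonate; 3 2,2-dimethylpent-4-enal
Product: 5 (5E,7E)-4,4-dimethylnona-1,5,7-triene, via lithiated phosphonate 4 (not isolated)
Conditions: n-BuLi, THF–DMPU, −78 °C; then 3, −78 °C → rt; then I2 (2 mol %), hexane, daylight, rt
Reagents that add atoms: n-butyllithium, [Li]CCCC (lithium in 4 only)
Why: Horner–Wadsworth–Emmons olefination with an allylic phosphonate anion, in which the non-enolisable α-quaternary aldehyde favours the E C5=C6 bond and iodine-catalysed equilibration moves residual Z isomers to the E,E-diene.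

Step 3
Reactants: 5 (5E,7E)-4,4-dimethylnona-1,5,7-triene
Product: 7 (5E,7E)-4,4-dimethylnona-5,7-dien-1-ol, via B-alkyl-9-BBN adduct 6 (not isolated)
Conditions: 9-BBN-H (1.05 equiv), THF, 0 °C → rt; then NaOH aq, H2O2, 0 °C
Reagents that add atoms: 9-borabicyclo[3.3.1]nonane, B1C2CCCC1CCC2 (boron fragment in 6 only); hydrogen peroxide, OO
Why: Chemoselective hydroboration–oxidation, since 9-BBN-H adds anti-Markovnikov to the monosubstituted terminal alkene much faster than to the disubstituted conjugated diene, so the hydroxyl ends up on C1.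

Step 4
Reactants: 7 (5E,7E)-4,4-dimethylnona-5,7-dien-1-ol
Product: 8 (5E,7E)-4,4-dimethylnona-5,7-dienal
Conditions: PhI(OAc)2, 2,2,6,6-tetramethylpiperidine-1-oxyl (10 mol %), CH2Cl2, rt
Reagents that add atoms: none
Why: Oxoammonium-mediated alcohol oxidation, which stops at the aldehyde and leaves the diene alone.

Step 5
Reactants: 9 but-2-yn-1-ol
Product: 10 tert-butyl(but-2-yn-1-yloxy)dimethylsilane
Conditions: TBSCl, imidazole, CH2Cl2, 0 °C → rt
Reagents that add atoms: tert-butyldimethylsilyl chloride, CC(C)(C)[Si](C)(C)Cl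
Why: Standard silylation of a primary alcohol, chosen because the bulky silyl ether is a weak Lewis base and should not compete for the boron catalyst of step 9.

Step 6
Reactants: 10 tert-butyl(but-2-yn-1-yloxy)dimethylsilane
Product: 12 (E)-tert-butyl[(3-iodobut-2-en-1-yl)oxy]dimethylsilane, via alkenylzirconocene chloride 11 (not isolated)
Conditions: Cp2Zr(H)Cl (1.3 equiv), THF, rt → 40 °C; then I2, 0 °C
Reagents that add atoms: chlorobis(cyclopentadienyl)hydridozirconium, [H][Zr](Cl)(C1C=CC=C1)C1C=CC=C1 (zirconium fragment in 11 only); iodine, II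
Why: Hydrozirconation–iodination, in which H and Zr add syn, equilibration with a slight excess of hydride places zirconium next to the small methyl group, and iodinolysis with retention gives the E iodide with methyl and CH2O cis.

Step 7
Reactants: 12 (E)-tert-butyl[(3-iodobut-2-en-1-yl)oxy]dimethylsilane; 8 (5E,7E)-4,4-dimethylnona-5,7-dienal
Product: 14 (2E,8E,10E)-1-(tert-butyldimethylsilyloxy)-3,7,7-trimethyldodeca-2,8,10-trien-4-ol (carbinol centre racemic), via alkenyllithium 13 (not isolated)
Conditions: t-BuLi (2 equiv), Et2O, −78 °C; then 8, −78 °C; then H2O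
Reagents that add atoms: tert-butyllithium, [Li]C(C)(C)C (lithium in 13 only)
Why: Lithium–iodine exchange with retention of alkene geometry followed by 1,2-addition to the aldehyde forms C1–C10, and the uncontrolled carbinol centre is erased in step 8.

Step 8
Reactants: 14 (2E,8E,10E)-1-(tert-butyldimethylsilyloxy)-3,7,7-trimethyldodeca-2,8,10-trien-4-ol
Product: 15 (2E,8E,10E)-1-(tert-butyldimethylsilyloxy)-3,7,7-trimethyldodeca-2,8,10-trien-4-one
Conditions: MnO2 (activated, excess), CH2Cl2, 0 °C; used at once
Reagents that add atoms: none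
Why: Neutral MnO2 oxidation of an allylic alcohol gives the E-enone without touching diene or silyl ether, and cold handling keeps the uncatalysed cycloaddition from starting.

Step 9
Reactants: 15 (2E,8E,10E)-1-(tert-butyldimethylsilyloxy)-3,7,7-trimethyldodeca-2,8,10-trien-4-one
Product: 16 (5βH,8βH,9αH)-11-(tert-butyldimethylsilyloxy)drim-6-en-1-one (cis-fused; C10 methyl β; C8 methyl α; C9 CH2OTBS β)
Conditions: (S)-3,3-diphenyl-1-(2-methylphenyl)tetrahydro-1H,3H-pyrrolo[1,2-c][1,3,2]oxazaborole (20 mol %), (CF3SO2)2NH (18 mol %), CH2Cl2 (0.05 M), −78 → −40 °C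
Reagents that add atoms: none
Why: The cationic boron binds the C1 carbonyl of the s-cis enone, lowers its LUMO and triggers a concerted, asynchronous, suprafacial [4+2] addition in which C10 bonds to C5 and C9 to C8. The closest known reactions are the cis-selective intramolecular Diels–Alder cyclisations of 1,7,9-decatrien-3-ones and the intramolecular and transannular Diels–Alder reactions of enals and enones run with triflimide-activated oxazaborolidines. Ring B (C5–C10) closes as the cyclohexene of the cycloaddition through both new bonds, and ring A (C1–C5, C10) closes in the same event through the C5–C10 bond because the four-atom tether C1–C4 joins the diene terminus to the dienophile (type 1, fused mode). C5 and the transient C8 are fixed by the E,E-diene (C4 and the C8 methyl are both outer substituents and end up cis, α), C9 and C10 by the E-enone (C11 and the C10 methyl stay cis, β), and the two pairs are related by the endo position of the C1 carbonyl, which brings C1 to the face of C4 and so makes H5 and the C10 methyl cis. The absolute configuration is set by the catalyst, whose aryl groups cover one face of the bound enone. The step needs endo over exo folding, which the Lewis-acid-enhanced overlap of the complexed carbonyl with C6–C7 and the known cis preference of this tether secure, and catalysed over thermal turnover, which the sluggishness of the α-methyl β-alkyl enone at low temperature secures.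

Step 10
Reactants: 16 (5βH,8βH,9αH)-11-(tert-butyldimethylsilyloxy)drim-6-en-1-one
Product: 17 1-(4-methylbenzenesulfonyl)hydrazone of 16 (C=N geometry immaterial)
Conditions: TsNHNH2, 4 Å molecular sieves, THF, 60 °C
Reagents that add atoms: 4-methylbenzenesulfonohydrazide, Cc1ccc(cc1)S(=O)(=O)NN
Why: Ketone–sulfonylhydrazide condensation, feasible next to quaternary C10 because C2 is a free methylene, and run without added acid so that the silyl ether is kept.

Step 11
Reactants: 17 1-(4-methylbenzenesulfonyl)hydrazone of 16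
Product: 20 (5βH,8βH,9αH)-11-(tert-butyldimethylsilyloxy)drim-6-ene, via N-boryl tosylhydrazine 18 (not isolated), via alkyl diazene 19 (not isolated)
Conditions: catecholborane, CHCl3, −10 °C → rt; then NaOAc·3H2O, reflux
Reagents that add atoms: catecholborane, B1Oc2ccccc2O1 (boron fragment in 18 only)
Why: Caglioti-type tosylhydrazone reduction, in which hydride adds to C=N, acetate induces loss of sulfinate and the diazene extrudes N2 to leave CH2 at C1, while the isolated alkene, the silyl ether and the four stereocentres are inert.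

Step 12
Reactants: 20 (5βH,8βH,9αH)-11-(tert-butyldimethylsilyloxy)drim-6-ene
Product: 21 (5βH,8βH,9αH)-6β,7β-epoxy-11-(tert-butyldimethylsilyloxy)drimane
Conditions: mCPBA, CH2Cl2, 0 °C
Reagents that add atoms: 3-chloroperoxybenzoic acid, OOC(=O)c1cccc(Cl)c1
Why: Prilezhaev epoxidation from the convex β face (the side of H5 and H8), because the α face is covered by folded ring A, its C4 methyl groups and the 8α-methyl, which sets C6 and C7 as the β-epoxide.

Step 13
Reactants: 21 (5βH,8βH,9αH)-6β,7β-epoxy-11-(tert-butyldimethylsilyloxy)drimane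
Product: 22 (5βH,9αH)-11-(tert-butyldimethylsilyloxy)drim-7-en-6β-ol
Conditions: 2,2,6,6-tetramethylpiperidine, n-BuLi, then Et2AlCl, toluene, 0 °C; then 21, 0 °C → rt; aqueous work-up
Reagents that add atoms: none
Why: Aluminium amide promoted epoxide-to-allylic-alcohol isomerisation, in which aluminium binds the epoxide oxygen and the amide removes a syn β-hydrogen through a cyclic transition state; H8β is reachable whereas H5β is buried between quaternary C4 and C10, so C7–O breaks, the transient C8 centre is erased and C6 keeps its β oxygen.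

Step 14
Reactants: 22 (5βH,9αH)-11-(tert-butyldimethylsilyloxy)drim-7-en-6β-ol
Product: 23 (5βH,9αH)-11-(tert-butyldimethylsilyloxy)drim-7-en-6-one
Conditions: Dess–Martin periodinane, NaHCO3, CH2Cl2, 0 °C
Reagents that add atoms: none
Why: Dess–Martin oxidation under bicarbonate buffering removes the wrong C6 configuration without enolising the now α-carbonyl C5–H, so the cis ring fusion is kept.

Step 15
Reactants: 23 (5βH,9αH)-11-(tert-butyldimethylsilyloxy)drim-7-en-6-one
Product: 24 (5βH,9αH)-11-(tert-butyldimethylsilyloxy)drim-7-en-6α-ol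
Conditions: NaBH4, CeCl3·7H2O, MeOH, −78 °C
Reagents that add atoms: none
Why: Luche 1,2-reduction, in which hydride enters from the convex β face because ring A and the C4 methyl groups shield the α face, setting C6 as the α-alcohol, while the cold, near-neutral medium leaves C5–H untouched.

Step 16
Reactants: 24 (5βH,9αH)-11-(tert-butyldimethylsilyloxy)drim-7-en-6α-ol
Product: 25 (5βH,9αH)-11-(tert-butyldimethylsilyloxy)drim-7-en-6α-yl acetate
Conditions: Ac2O, pyridine, 4-(dimethylamino)pyridine (10 mol %), CH2Cl2, rt
Reagents that add atoms: acetic anhydride, CC(=O)OC(C)=O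
Why: Nucleophile-catalysed O-acylation of the secondary alcohol, which proceeds with retention at C6.

Step 17
Reactants: 25 (5βH,9αH)-11-(tert-butyldimethylsilyloxy)drim-7-en-6α-yl acetate
Product: 26 (5βH,9αH)-11-hydroxydrim-7-en-6α-yl acetate
Conditions: HF·pyridine, THF, 0 °C → rt
Reagents that add atoms: none
Why: Fluoride-driven Si–O cleavage in a mildly acidic medium, which avoids the acetate hydrolysis or migration that basic fluoride could cause.

Step 18
Reactants: 26 (5βH,9αH)-11-hydroxydrim-7-en-6α-yl acetate
Product: 27 (5βH,9αH)-11-oxodrim-7-en-6α-yl acetate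
Conditions: Dess–Martin periodinane, NaHCO3, CH2Cl2, 0 °C
Reagents that add atoms: none
Why: Buffered, non-basic Dess–Martin oxidation gives the β,γ-unsaturated aldehyde without epimerising C9 or moving the alkene into conjugation.

Step 19
Reactants: 27 (5βH,9αH)-11-oxodrim-7-en-6α-yl acetate; 28 1-(triphenylphosphoranylidene)propan-2-one
Product: 29 (11E)-6α-acetoxy-5βH-14,15-dinorlabda-7,11-dien-13-one
Conditions: 28 (3 equiv), toluene, 90 °C
Reagents that add atoms: none
Why: Wittig olefination with a stabilised ylide, which is E-selective and too weakly basic to deprotonate C9–H.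

Step 20
Reactants: 29 (11E)-6α-acetoxy-5βH-14,15-dinorlabda-7,11-dien-13-one
Product: 30 (11E)-6α-acetoxy-7β,8β-epoxy-5βH-14,15-dinorlabd-11-en-13-one
Conditions: mCPBA, NaHCO3, CH2Cl2, 0 °C
Reagents that add atoms: 3-chloroperoxybenzoic acid, OOC(=O)c1cccc(Cl)c1
Why: Prilezhaev epoxidation, chemoselective for the trisubstituted C7=C8 alkene over the electron-poor enone and directed to the convex β face because ring A and the 6α-acetoxy group occupy the α face, which sets C7.

Step 21
Reactants: 30 (11E)-6α-acetoxy-7β,8β-epoxy-5βH-14,15-dinorlabd-11-en-13-one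
Product: 31 (11E)-6α-acetoxy-7β,8α-dihydroxy-5βH-14,15-dinorlabd-11-en-13-one (CNP0136046.2)
Conditions: HClO4 (5 mol %), THF–H2O, 0 °C
Reagents that add atoms: water, O
Why: Acid-catalysed trans-diaxial epoxide hydrolysis, in which the tertiary C8–O bond, remote from the electron-withdrawing acetate, is the one loosened and water attacks C8 anti from the α face with inversion (8α-OH, 8β-methyl), while C7 keeps its β oxygen and the cold dilute acid spares the acetate.

Compound list
1 | (E)-crotyl bromide | C/C=C/CBr | starting material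
2 | diethyl (E)-but-2-en-1-ylphosphonate | C/C=C/CP(=O)(OCC)OCC | intermediate
3 | 2,2-dimethylpent-4-enal | C=CCC(C)(C)C=O | starting material
4 | lithiated diethyl (E)-but-2-en-1-ylphosphonate | [Li]C(/C=C/C)P(=O)(OCC)OCC | intermediate
5 | (5E,7E)-4,4-dimethylnona-1,5,7-triene | C=CCC(C)(C)/C=C/C=C/C | intermediate
6 | 9-[(5E,7E)-4,4-dimethylnona-5,7-dien-1-yl]-9-borabicyclo[3.3.1]nonane | C/C=C/C=C/C(C)(C)CCCB1C2CCCC1CCC2 | intermediate
7 | (5E,7E)-4,4-dimethylnona-5,7-dien-1-ol | C/C=C/C=C/C(C)(C)CCCO | intermediate
8 | (5E,7E)-4,4-dimethylnona-5,7-dienal | C/C=C/C=C/C(C)(C)CCC=O | intermediate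
9 | but-2-yn-1-ol | CC#CCO | starting material
10 | tert-butyl(but-2-yn-1-yloxy)dimethylsilane | CC#CCO[Si](C)(C)C(C)(C)C | intermediate
11 | (E)-alkenylzirconocene chloride (Zr on the methyl-bearing carbon, trans to CH2OTBS) | Cl[Zr](C1C=CC=C1)(C1C=CC=C1)/C(C)=C/CO[Si](C)(C)C(C)(C)C | intermediate
12 | (E)-tert-butyl[(3-iodobut-2-en-1-yl)oxy]dimethylsilane | C/C(I)=C\CO[Si](C)(C)C(C)(C)C | intermediate
13 | (Z)-4-(tert-butyldimethylsilyloxy)but-2-en-2-yllithium | [Li]/C(C)=C/CO[Si](C)(C)C(C)(C)C | intermediate
14 | (2E,8E,10E)-1-(tert-butyldimethylsilyloxy)-3,7,7-trimethyldodeca-2,8,10-trien-4-ol (carbinol centre racemic) | C/C=C/C=C/C(C)(C)CCC(O)/C(C)=C/CO[Si](C)(C)C(C)(C)C | intermediate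
15 | (2E,8E,10E)-1-(tert-butyldimethylsilyloxy)-3,7,7-trimethyldodeca-2,8,10-trien-4-one | CC(C)(C)[Si](C)(C)OC/C=C(\C)C(=O)CCC(C)(C)/C=C/C=C/C | intermediate
16 | (5βH,8βH,9αH)-11-(tert-butyldimethylsilyloxy)drim-6-en-1-one | CC(C)(C)[Si](C)(C)OC[C@H]1[C@H](C)C=C[C@@H]2C(C)(C)CCC(=O)[C@@]21C | intermediate
17 | 1-(4-methylbenzenesulfonyl)hydrazone of 16 | CC(C)(C)[Si](C)(C)OC[C@H]1[C@H](C)C=C[C@@H]2C(C)(C)CCC(=NNS(=O)(=O)c3ccc(C)cc3)[C@@]21C | intermediate
18 | N-(1,3,2-benzodioxaborol-2-yl) tosylhydrazine at C1 (C1 configuration undefined, lost in the same step) | CC(C)(C)[Si](C)(C)OC[C@H]1[C@H](C)C=C[C@@H]2C(C)(C)CCC(N(NS(=O)(=O)c3ccc(C)cc3)B3Oc4ccccc4O3)[C@@]21C | intermediate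
19 | C1 monoalkyl diazene (C1 configuration undefined, lost in the same step) | CC(C)(C)[Si](C)(C)OC[C@H]1[C@H](C)C=C[C@@H]2C(C)(C)CCC(N=N)[C@@]21C | intermediate
20 | (5βH,8βH,9αH)-11-(tert-butyldimethylsilyloxy)drim-6-ene | CC(C)(C)[Si](C)(C)OC[C@H]1[C@H](C)C=C[C@@H]2C(C)(C)CCC[C@@]21C | intermediate
21 | (5βH,8βH,9αH)-6β,7β-epoxy-11-(tert-butyldimethylsilyloxy)drimane | CC(C)(C)[Si](C)(C)OC[C@H]1[C@H](C)[C@H]3O[C@H]3[C@@H]2C(C)(C)CCC[C@@]21C | intermediate
22 | (5βH,9αH)-11-(tert-butyldimethylsilyloxy)drim-7-en-6β-ol | CC(C)(C)[Si](C)(C)OC[C@H]1C(C)=C[C@@H](O)[C@@H]2C(C)(C)CCC[C@@]21C | intermediate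
23 | (5βH,9αH)-11-(tert-butyldimethylsilyloxy)drim-7-en-6-one | CC(C)(C)[Si](C)(C)OC[C@H]1C(C)=CC(=O)[C@@H]2C(C)(C)CCC[C@@]21C | intermediate
24 | (5βH,9αH)-11-(tert-butyldimethylsilyloxy)drim-7-en-6α-ol | CC(C)(C)[Si](C)(C)OC[C@H]1C(C)=C[C@H](O)[C@@H]2C(C)(C)CCC[C@@]21C | intermediate
25 | (5βH,9αH)-11-(tert-butyldimethylsilyloxy)drim-7-en-6α-yl acetate | CC(C)(C)[Si](C)(C)OC[C@H]1C(C)=C[C@H](OC(C)=O)[C@@H]2C(C)(C)CCC[C@@]21C | intermediate
26 | (5βH,9αH)-11-hydroxydrim-7-en-6α-yl acetate | OC[C@H]1C(C)=C[C@H](OC(C)=O)[C@@H]2C(C)(C)CCC[C@@]21C | intermediate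
27 | (5βH,9αH)-11-oxodrim-7-en-6α-yl acetate | O=C[C@H]1C(C)=C[C@H](OC(C)=O)[C@@H]2C(C)(C)CCC[C@@]21C | intermediate
28 | 1-(triphenylphosphoranylidene)propan-2-one | CC(=O)C=P(c1ccccc1)(c1ccccc1)c1ccccc1 | starting material
29 | (11E)-6α-acetoxy-5βH-14,15-dinorlabda-7,11-dien-13-one | CC(=O)/C=C/[C@H]1C(C)=C[C@H](OC(C)=O)[C@@H]2C(C)(C)CCC[C@@]21C | intermediate
30 | (11E)-6α-acetoxy-7β,8β-epoxy-5βH-14,15-dinorlabd-11-en-13-one | CC(=O)/C=C/[C@H]1[C@@]3(C)O[C@H]3[C@H](OC(C)=O)[C@@H]2C(C)(C)CCC[C@@]21C | intermediate
31 | (5R,6R,7S,8S,9R,10S,11E)-6-acetoxy-7,8-dihydroxy-14,15-dinorlabd-11-en-13-one (6α-OAc, 7β-OH, 8α-OH, 5βH) | CC(=O)/C=C/[C@H]1[C@](C)(O)[C@@H](O)[C@H](OC(C)=O)[C@@H]2C(C)(C)CCC[C@@]21C | target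

Total step count: 21.
Longest linear sequence: 19 steps (steps 1–4 and 7–21); steps 5 and 6 form the side branch.

Steps most likely to fail

1. Step 9.
- Risk: the catalyst may discriminate poorly between the two enone faces, because the α-methyl enone offers no α-vinylic hydrogen for a second contact. Turnover may be slow enough for the uncatalysed racemic pathway to take part. Exo folding of the tether may erode the cis fusion.
- Fallback (racemic cycloaddition plus resolution): from 15, Et2AlCl in CH2Cl2 at −78 to −20 °C should give the racemic cis-octalone F1. HF·pyridine then frees the racemic keto alcohol F2. Esterification with (S)-2-methoxy-2-phenylacetic acid (N,N'-dicyclohexylcarbodiimide, 4-(dimethylamino)pyridine) gives the wanted mandelate-type ester F3 and its diastereomeric ester F4, to be separated by chromatography or crystallisation. K2CO3 in MeOH releases the enantiopure keto alcohol F5, and TBSCl with imidazole returns to the route at 16.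

2. Step 21.
- Risk: the positive charge developing at C8 may be discharged by loss of H9, which the enone activates, leading to conjugation instead of hydration. Water may enter with incomplete inversion or at C7. The 6α-acetate may take part in the opening or migrate to O7.
- Fallback (open the epoxide before the enone exists and let a hydroxyl group set the epoxide face): from 26, the free C11 hydroxyl directs VO(acac)2 (cat.) and t-BuOOH to the β face and should give the β-epoxy alcohol F6. The same dilute HClO4 hydrolysis, now without an enone beside C9, should give the triol monoacetate F7. PhI(OAc)2 with catalytic 2,2,6,6-tetramethylpiperidine-1-oxyl oxidises only the primary alcohol to the dihydroxy aldehyde F8. Wittig olefination with 28 rejoins the route at 31.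

3. Step 19.
- Risk: the weakly nucleophilic ylide may add slowly to the neopentyl-type aldehyde. Prolonged heating could then move the C7=C8 alkene into conjugation with the aldehyde or epimerise C9.
- Fallback (small reactive ylide, then metathesis): from 27, methylenation with Ph3P=CH2 (Ph3PCH3Br, KN(SiMe3)2, THF, −78 °C) should give the 9β-vinyl compound F9. Cross metathesis with but-3-en-2-one (Hoveyda–Grubbs second-generation catalyst, CH2Cl2, 40 °C) returns to the route at 29.

Further compounds
F1 | step 9 | rac-(5βH,8βH,9αH)-11-(tert-butyldimethylsilyloxy)drim-6-en-1-one (racemate, relative configuration drawn) | CC(C)(C)[Si](C)(C)OC[C@H]1[C@H](C)C=C[C@@H]2C(C)(C)CCC(=O)[C@@]21C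
F2 | step 9 | rac-(5βH,8βH,9αH)-11-hydroxydrim-6-en-1-one (racemate, relative configuration drawn) | OC[C@H]1[C@H](C)C=C[C@@H]2C(C)(C)CCC(=O)[C@@]21C
F3 | step 9 | (S)-2-methoxy-2-phenylacetate of (5βH,8βH,9αH)-11-hydroxydrim-6-en-1-one (wanted diastereomer) | CO[C@H](C(=O)OC[C@H]1[C@H](C)C=C[C@@H]2C(C)(C)CCC(=O)[C@@]21C)c1ccccc1
F4 | step 9 | (S)-2-methoxy-2-phenylacetate of the mirror-image keto alcohol (unwanted diastereomer) | CO[C@H](C(=O)OC[C@@H]1[C@@H](C)C=C[C@H]2C(C)(C)CCC(=O)[C@]21C)c1ccccc1
F5 | step 9 | (5βH,8βH,9αH)-11-hydroxydrim-6-en-1-one (single enantiomer) | OC[C@H]1[C@H](C)C=C[C@@H]2C(C)(C)CCC(=O)[C@@]21C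
F6 | step 21 | (5βH,9αH)-7β,8β-epoxy-11-hydroxydriman-6α-yl acetate | OC[C@H]1[C@@]3(C)O[C@H]3[C@H](OC(C)=O)[C@@H]2C(C)(C)CCC[C@@]21C
F7 | step 21 | (5βH,9αH)-7β,8α,11-trihydroxydriman-6α-yl acetate | OC[C@H]1[C@](C)(O)[C@@H](O)[C@H](OC(C)=O)[C@@H]2C(C)(C)CCC[C@@]21C
F8 | step 21 | (5βH,9αH)-7β,8α-dihydroxy-11-oxodriman-6α-yl acetate | O=C[C@H]1[C@](C)(O)[C@@H](O)[C@H](OC(C)=O)[C@@H]2C(C)(C)CCC[C@@]21C
F9 | step 19 | (5βH,9αH)-9β-vinyl-11-nordrim-7-en-6α-yl acetate | C=C[C@H]1C(C)=C[C@H](OC(C)=O)[C@@H]2C(C)(C)CCC[C@@]21C
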